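## Analysis of the target

- The target is a drimane-type trans-decalin. Ring A is C1–C5 and C10; ring B is C5–C10. C8 carries an exocyclic methylene (C12), and C9 carries a CH2–O arm (C11) bound to O7 of a coumarin.
- There are five contiguous stereocentres: C3, C4, C5, C9 and C10. The C10 methyl, the C11 arm, the equatorial C3 hydroxyl and the axial C4 hydroxymethyl lie on one face. H5, H9 and the equatorial C4 methyl lie on the other.
- With the decalin numbered as a 1-substituted naphthalene the descriptors are 1R (C9), 4aS (C5), 5R (C4), 6R (C3) and 8aR (C10).
- The 1,1-disubstituted C8=C12 alkene moves into the ring under protic or Lewis acid. The coumarin lactone does not survive hydride, dissolving metal or strong base. Two primary alcohols (C11 and the C4 CH2OH) must be told apart.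
- The difficulty lies in two quaternary carbons (C4, C10) in a 1,3 relation, a tertiary C9 wedged between C10 and the methylene carbon, and the need for a single enantiomer.
- The strategy rests on ring A. C10 is a methyl-bearing quaternary carbon para to the oxygenated C3, and C4, ortho to C3, carries a carbon substituent. Ring A therefore maps onto a para-methyl salicylate: C3 is the phenol carbon, C4 the ester carbon and C5 the carbon that holds the side chain.
- The C9–C10 bond can then be made by the para carbon of the phenolate attacking an allyl unit C12=C8–C9 that hangs on C5 through C6–C7.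

## Retrosynthetic reasoning

Drimane atom numbers are used for every intermediate.

**C11–O(aryl) bond.** Target 24 is cut at the ether oxygen into alcohol 21 and umbelliferone 22, with the C3/C4 diol held as acetonide 23 during the coupling. The lactone of 22 would not survive the reductions, so it enters last. The acetonide takes the second primary alcohol out of the etherification. The forward reaction is a redox condensation at a primary, β-branched carbinol, followed by a hydrolysis mild enough to leave C8=C12 in place.

**Oxidation level at C3 and at the C4 carbon.** Alcohol 21 goes back through silyl ether 20 and diol 19 to keto ester 18. The C3 hydroxyl comes from the ketone and the C4 CH2OH from the ester, so both carbons keep the oxygen and the ester of the aromatic start. Hydride has to enter C3 axially, on the face away from the axial ester.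

**C4–CH3 and C5–H bonds, and C12–H.** Keto ester 18 is cut at the C4 methyl and at H5 (through enolate 17) to vinyl iodide 16. One dissolving-metal operation has to do three things:
- add hydrogen at C5 trans to the C10 methyl;
- methylate the β-keto ester enolate on the face away from that methyl;
- replace the C12 iodine by hydrogen.

Iodide 16 comes from vinylsilane 15 by ipso substitution at C12, and 15 from dienone 14 by saturating C1=C2. Acid protodesilylation is avoided because it would protonate the product alkene about as easily as the vinylsilane.

**C9–C10 bond (key disconnection).** Dienone 14 is cut between C9 and C10 to phenol 13. This one bond closes ring B, makes the quaternary C10, sets C9 and C10 together and dearomatises ring A to an enone ester ready for reductive methylation. Two points decide the substitution of the allyl unit.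
- Regiochemistry. The tether reaches the allyl unit at its central carbon C8, so attack of C10 on C12 would also close a six-membered ring. Ring size therefore does not protect C9, and a bare CH2 terminus at C12 would be the favoured site. A trimethylsilyl group on C12 is carried as a spectator, because stabilised nucleophiles add to silyl-substituted allylpalladium complexes at the terminus remote from silicon.
- Stereochemistry. With both termini substituted, the enantiomeric allyl complexes no longer interconvert by η3–η1–η3 exchange. A racemic carbonate would not converge, so 13 is made as the (S)-carbonate and its configuration is transferred to C9 with net retention.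

**Carbonate, C9 carbinol and C8–C9 bond.** Phenol 13 comes from its methoxymethyl ether 12, and 12 from (S)-alcohol 11. Alcohol 11 is reached from racemic alcohol 9 by oxidation to enone 10 and catalyst-controlled reduction. Alcohol 9 is cut at C8–C9 into silylalkyne 7 and aldehyde 8. A nickel-catalysed reductive coupling forms this bond at the alkyne carbon remote from silicon and adds hydrogen syn. The same silyl group thus directs both this coupling and the later allylation.

**C6–C7 bond.** Alkyne 7 is cut between the benzylic carbon and the propargylic carbon into toluate 4 and bromide 5. The methyl group ortho to the ester is deprotonated selectively (anion 6), so the chain is attached to C5 of the future ring A without any prior functionalisation.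

**C10–CH3 bond on the arene.** Toluate 4 goes back through bromide 3 and bromophenol 2 to commercial salicylate 1. The position para to the phenol is the most reactive one, and a cross-coupling puts the future C10 methyl there.

## Alternatives that were turned down

**Alternative 1:** silicon-tethered radical delivery of C14 from the C3 oxygen.
- Disconnection: the C4–C14 bond. The precursor is A1, a (bromomethyl)dimethylsilyl ether on O3 of a 4,10-dimethyl-Δ4-octalin with a ketal at C9.
- Key step: under tin hydride chain conditions the silylmethyl radical adds 5-exo to C4, and the C5 radical is then reduced. This gives oxasilolane A2, and a later C–Si oxidation frees the C3 hydroxyl and the C4 CH2OH.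
- For: the tether forces C14 onto the face of O3, which fixes the C3/C4 relation more securely than an enolate alkylation. The reaction class is well established, so this key step is stronger on precedent. Octalin cores of this kind are available in enantioenriched form from a Robinson annulation.
- Against: the step solves C4 only. A2 has no function at C8 and only a masked ketone at C9. The whole C8=C12/C9–C11 array, with the C9 stereocentre next to quaternary C10, would have to be built afterwards by homologation at C9, oxidation at C8 and olefination.
- Comparison: the chosen route offers a less certain key step, but that step delivers exactly the array that A2 lacks. C4 is left to a classical reductive methylation.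

**Alternative 2:** intramolecular Diels–Alder reaction of an acyclic triene.
- Disconnection: C5–C10 and C8–C9 together. The precursor is triene A3, an (E)-3-methyl enoate linked through C1–C4 (with the C3/C4 acetonide) to an (E,E)-1-silyloxy diene.
- Key step: a thermal [4+2] cycloaddition that closes rings A and B at once and gives octalin A4.
- For: two rings, two C–C bonds and four stereocentres (C5, C8, C9, C10) form in one step without reagents. On bonds per step it is stronger than the chosen key step.
- Against: the dienophile is a β,β-disubstituted enoate that must create quaternary C10, and the diene terminus C5 sits next to quaternary C4. Forcing temperatures are to be expected, under which the silyl dienol ether is fragile and trans-selectivity of the ring fusion is not assured. A3 already needs C3 and quaternary C4 made in an open chain. A4 still needs C6=C7 saturated, and C8 taken from silyl ether to ketone to methylene beside an epimerisable C9 ester.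
- Comparison: the chosen route makes one ring in its key step, but from a flat, cheap arene and with C8=C12 already present (masked as the vinylsilane).

**Alternative 3:** borylative enyne cyclisation.
- Disconnection: the C8–C9 bond (ring B) and a C11–B bond. The precursor is A5, ring A carrying a butynyl chain on C5 and methyl plus vinyl on C10.
- Key step: a palladium hydride adds to the terminal alkyne to give an alkenylpalladium at C8. This inserts the vinyl group, and the C11–palladium bond is captured by a diboron reagent, giving boronate A6.
- For: A6 holds the methylene/CH/CH2–B array in final form. Oxidation, etherification and unmasking would finish the synthesis, so its endgame is shorter than the chosen one.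
- Against: A5 must already contain C3, C4, C5 and C10, including both quaternary carbons, on a monocyclic ring. The hardest stereochemical work is moved into the precursor. The key step sets only C9, and nothing in A5 secures the face of the vinyl insertion. Such cyclisations are established mainly for five-membered rings, and a six-membered closure onto a neopentyl-type vinyl group is an extension.
- Comparison: the chosen route sets C9 and C10 together and derives C3, C4 and C5 afterwards by substrate control.

Key step: step 10

Remark 1: drimane numbering is used throughout (C11 is the CH2O carbon on C9, C12 the exocyclic carbon on C8, C14 the oxygenated carbon on C4).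

Remark 2: which enantiomer of the diphosphine is matched to (S)-13 cannot be derived in advance. The (R,R) ligand is written, and the (S,S) ligand replaces it if that one proves matched. The configuration of 14 follows from the carbonate in either case.

Remark 3: in the oxazaborolidine reduction the silyl-substituted alkenyl group is taken as the large substituent.

## Route

Step 1
Reactants: 1 methyl 2-hydroxy-6-methylbenzoate
Product: 2 methyl 3-bromo-6-hydroxy-2-methylbenzoate
Conditions: NBS, MeCN, 0 °C to rt
Reagents that add atoms: N-bromosuccinimide, O=C1CCC(=O)N1Br
Why: Electrophilic aromatic bromination; the position para to the hydrogen-bonded phenol (and ortho to the methyl) is the most activated, so bromine should enter at the future C10.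

Step 2
Reactants: 2 methyl 3-bromo-6-hydroxy-2-methylbenzoate
Product: 3 methyl 3-bromo-6-(methoxymethoxy)-2-methylbenzoate
Conditions: NaH, MOMCl, THF/DMF, 0 °C to rt
Reagents that add atoms: chloromethyl methyl ether, COCCl
Why: Williamson-type O-alkylation of the phenoxide; the acetal ether masks the acidic phenol for the base-mediated step 4 and is removable later by chelation-assisted cleavage.

Step 3
Reactants: 3 methyl 3-bromo-6-(methoxymethoxy)-2-methylbenzoate
Product: 4 methyl 6-(methoxymethoxy)-2,3-dimethylbenzoate
Conditions: trimethylboroxine, PdCl2(dppf) (5 mol %), K2CO3, 1,4-dioxane/H2O, 100 °C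
Reagents that add atoms: trimethylboroxine, CB1OB(C)OB(C)O1
Why: Suzuki–Miyaura methylation of an aryl bromide; the doubly ortho-substituted methyl ester is too hindered to saponify under the carbonate conditions.

Step 4
Reactants: 4 methyl 6-(methoxymethoxy)-2,3-dimethylbenzoate; 5 3-bromo-1-(trimethylsilyl)prop-1-yne
Product: 7 methyl 6-(methoxymethoxy)-3-methyl-2-[4-(trimethylsilyl)but-3-yn-1-yl]benzoate, via benzylic lithium species 6 (not isolated)
Conditions: LiN(iPr)2, THF, −78 °C; then 5, −78 to −30 °C
Reagents that add atoms: none
Why: Lateral lithiation of an ortho-toluate; only the methyl ortho to the ester gives an ester-stabilised benzylic anion, which should displace the propargylic bromide by SN2 and form C6–C7.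

Step 5
Reactants: 7 methyl 6-(methoxymethoxy)-3-methyl-2-[4-(trimethylsilyl)but-3-yn-1-yl]benzoate; 8 (tert-butyldimethylsilyloxy)acetaldehyde
Product: 9 methyl 2-[(3E)-5-{[tert-butyl(dimethyl)silyl]oxy}-4-hydroxy-3-[(trimethylsilyl)methylidene]pentyl]-6-(methoxymethoxy)-3-methylbenzoate (racemic at C9)
Conditions: Ni(cod)2 (10 mol %), PBu3 (20 mol %), Et3B, toluene, rt
Reagents that add atoms: none
Why: Nickel-catalysed reductive coupling of an alkyne and an aldehyde through an oxanickelacycle; with silylalkynes the C–C bond forms at the carbon remote from silicon (C8–C9) and hydrogen is delivered syn, which gives the (E)-vinylsilane with silicon on C12.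

Step 6
Reactants: 9 racemic allylic alcohol
Product: 10 methyl 2-[(3E)-5-{[tert-butyl(dimethyl)silyl]oxy}-4-oxo-3-[(trimethylsilyl)methylidene]pentyl]-6-(methoxymethoxy)-3-methylbenzoate
Conditions: DMP (triacetoxy periodinane), CH2Cl2, 0 °C to rt
Reagents that add atoms: none
Why: Periodinane oxidation of a secondary allylic alcohol under near-neutral conditions; it removes the uncontrolled C9 stereocentre so that it can be reset.

Step 7
Reactants: 10 enone
Product: 11 methyl 2-[(3E,4S)-5-{[tert-butyl(dimethyl)silyl]oxy}-4-hydroxy-3-[(trimethylsilyl)methylidene]pentyl]-6-(methoxymethoxy)-3-methylbenzoate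
Conditions: (S)-2-methyl-CBS-oxazaborolidine (20 mol %), catecholborane, toluene, −78 °C
Reagents that add atoms: none
Why: Corey–Bakshi–Shibata reduction; the α-substituted, silyl-bearing alkenyl group acts as the large substituent and CH2OTBS as the small one, so the (S)-catalyst should deliver hydride to give the (S)-carbinol at C9 by 1,2-reduction.

Step 8
Reactants: 11 (S)-allylic alcohol
Product: 12 methyl 2-[(3E,4S)-5-{[tert-butyl(dimethyl)silyl]oxy}-4-[(methoxycarbonyl)oxy]-3-[(trimethylsilyl)methylidene]pentyl]-6-(methoxymethoxy)-3-methylbenzoate
Conditions: ClCO2Me, pyridine, DMAP (cat.), CH2Cl2, 0 °C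
Reagents that add atoms: methyl chloroformate, COC(=O)Cl
Why: Acylation of the secondary alcohol to the allylic methyl carbonate without touching the stereocentre; the carbonate later supplies its own base (methoxide) on ionisation.

Step 9
Reactants: 12 carbonate methoxymethyl ether
Product: 13 methyl 2-[(3E,4S)-5-{[tert-butyl(dimethyl)silyl]oxy}-4-[(methoxycarbonyl)oxy]-3-[(trimethylsilyl)methylidene]pentyl]-6-hydroxy-3-methylbenzoate
Conditions: ZnBr2, n-PrSH, CH2Cl2, 0 °C, 10 min
Reagents that add atoms: none
Why: Lewis acid/thiol cleavage of an aryl methoxymethyl ether, helped by chelation to the ortho ester; the short, cold exposure should spare the primary silyl ether, the vinylsilane and the allylic carbonate.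

Step 10
Reactants: 13 (S)-carbonate with free phenol
Product: 14 methyl (4aS,5S,6E)-5-({[tert-butyl(dimethyl)silyl]oxy}methyl)-4a-methyl-2-oxo-6-[(trimethylsilyl)methylidene]-2,4a,5,6,7,8-hexahydronaphthalene-1-carboxylate
Conditions: Pd2(dba)3·CHCl3 (2.5 mol %), (1R,2R)-N,N′-bis[2-(diphenylphosphino)benzoyl]cyclohexane-1,2-diamine (7.5 mol %), CH2Cl2 (0.01 M), rt to 40 °C
Reagents that add atoms: none
Why: Proposed new method: zerovalent palladium should add to the C8=C12 alkene of 13 anti to the carbonate and ionise it (CO2 and methoxide leave; methoxide takes the phenol proton), and the para carbon C10 of the phenolate should attack C9 of the cationic η3-allyl (C12–C8–C9) on the face away from palladium, which forms C9–C10, closes ring B and leaves ring A as a cross-conjugated dienone. The closest known reaction type is the palladium- or iridium-catalysed intramolecular allylic dearomatisation (Tsuji–Trost alkylation) of para-tethered phenols to spirocyclohexadienones; here the tether sits meta to the oxygen, so a fused ring and a quaternary C10 result. Ring B closes as a six-membered ring in the exo mode: C9 is the attacked ring atom and the restored C8=C12 bond stays outside the ring. C9 is set by the carbonate stereocentre: ionisation and attack are both inversions, so C10 takes the place of the carbonate oxygen, and since both allyl termini are substituted, η3–η1–η3 exchange cannot turn one enantiomeric allyl complex into the other. C10 is set relative to C9 by the chair-like closure, in which the C10 methyl is forced pseudo-axial and the CH2OTBS arm takes the equatorial (anti-allyl) position next to that methyl, away from the face of ring A. The step needs attack at C9 and not at C12, which ring size cannot decide because both would be six-membered closures; the C12 silyl group decides it, since stabilised nucleophiles add to silyl-substituted allylpalladium complexes at the terminus remote from silicon. It needs para attack (C10) and not ortho attack (C4): only C10 attack keeps the ester conjugated (C5=C4–CO2Me), and C4 is shielded by the hydrogen-bonded ester; O-allylation would need an eight-membered ring and is reversible. The diphosphine is used as the enantiomer matched to (S)-13, so that residual (R)-13 reacts more slowly.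

Step 11
Reactants: 14 bicyclic dienone ester
Product: 15 methyl (4aS,5S,6E)-5-({[tert-butyl(dimethyl)silyl]oxy}methyl)-4a-methyl-2-oxo-6-[(trimethylsilyl)methylidene]-2,3,4,4a,5,6,7,8-octahydronaphthalene-1-carboxylate
Conditions: H2 (1 atm), RhCl(PPh3)3 (10 mol %), benzene, rt
Reagents that add atoms: none
Why: Homogeneous hydrogenation discriminates by substitution: the cis-disubstituted C1=C2 bond of a cross-conjugated dienone is reduced, while the tetrasubstituted C4=C5 and the silyl-bearing trisubstituted C8=C12 should stay.

Step 12
Reactants: 15 enone ester vinylsilane
Product: 16 methyl (4aS,5S,6E)-5-({[tert-butyl(dimethyl)silyl]oxy}methyl)-6-(iodomethylidene)-4a-methyl-2-oxo-2,3,4,4a,5,6,7,8-octahydronaphthalene-1-carboxylate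
Conditions: NIS, (CF3)2CHOH, 0 °C
Reagents that add atoms: N-iodosuccinimide, O=C1CCC(=O)N1I
Why: Iododesilylation by ipso attack of electrophilic iodine at C12 and loss of silicon from the β-silyl cation; it is not acidic enough to move the double bond, and the electron-poor C4=C5 is inert.

Step 13
Reactants: 16 enone ester vinyl iodide
Product: 18 methyl (1S,4aR,5R,8aS)-5-({[tert-butyl(dimethyl)silyl]oxy}methyl)-1,4a-dimethyl-6-methylidene-2-oxodecahydronaphthalene-1-carboxylate, via lithium enolate 17 (not isolated)
Conditions: Li (4.4 equiv), NH3(l)/THF, t-BuOH (2.0 equiv), −78 °C; then MeI, −78 to −33 °C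
Reagents that add atoms: iodomethane, CI
Why: Dissolving-metal reductive alkylation of a β-keto ester enone: C5 is protonated axially, trans to the C10 methyl, and enolate 17 is methylated on the face away from that axial methyl, so the ester ends axial and the new methyl equatorial at C4. The same electrons cleave the C12–I bond, and the vinyl anion is protonated to the exocyclic methylene.

Step 14
Reactants: 18 keto ester
Product: 19 (1R,2R,4aR,5R,8aS)-5-({[tert-butyl(dimethyl)silyl]oxy}methyl)-1-(hydroxymethyl)-1,4a-dimethyl-6-methylidenedecahydronaphthalen-2-ol
Conditions: LiAlH4, THF, 0 °C to reflux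
Reagents that add atoms: none
Why: Hydride reduction of ketone and ester; hydride should enter C3 axially from the face opposite the axial C4 ester and the C10 methyl, giving the equatorial C3 alcohol cis to the C4 CH2OH.

Step 15
Reactants: 19 diol
Product: 20 acetonide of 19 (2,2-dimethyl-1,3-dioxane across O3 and the C4 CH2O; C11 silyl ether kept; configuration as in 19)
Conditions: 2,2-dimethoxypropane, PPTS (cat.), CH2Cl2, rt
Reagents that add atoms: 2,2-dimethoxypropane, COC(C)(C)OC
Why: Transacetalisation of a 1,3-diol to a six-membered isopropylidene acetal; the catalytic pyridinium acid is too weak to move C8=C12 or cleave the silyl ether.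

Step 16
Reactants: 20 acetonide silyl ether
Product: 21 acetonide alcohol (free C11 hydroxyl; configuration as in 19)
Conditions: Bu4NF, THF, rt
Reagents that add atoms: none
Why: Fluoride cleavage of the primary silyl ether; the acetonide and the alkene are inert to fluoride.

Step 17
Reactants: 21 acetonide alcohol; 22 umbelliferone (7-hydroxy-2H-chromen-2-one)
Product: 23 acetonide of 24 (C11 ether to O7 of the coumarin)
Conditions: PPh3, DIAD, THF, 0 to 40 °C
Reagents that add atoms: none
Why: Mitsunobu etherification; the acidic phenol of 22 displaces the activated primary C11 oxygen, no stereocentre is involved, and the only other hydroxyls are tied up in the acetonide.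

Step 18
Reactants: 23 acetonide ether
Product: 24 7-{[(1R,4aS,5R,6R,8aR)-6-hydroxy-5-(hydroxymethyl)-5,8a-dimethyl-2-methylidenedecahydronaphthalen-1-yl]methoxy}-2H-chromen-2-one (target)
Conditions: AcOH/H2O (4:1), 40 °C
Reagents that add atoms: none
Why: Acid hydrolysis of the isopropylidene acetal with a weak acid, which should leave the exocyclic alkene, the aryl ether and the lactone untouched.

## Compound list

1 | methyl 2-hydroxy-6-methylbenzoate | COC(=O)c1c(C)cccc1O | starting material
2 | methyl 3-bromo-6-hydroxy-2-methylbenzoate | COC(=O)c1c(C)c(Br)ccc1O | intermediate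
3 | methyl 3-bromo-6-(methoxymethoxy)-2-methylbenzoate | COCOc1ccc(Br)c(C)c1C(=O)OC | intermediate
4 | methyl 6-(methoxymethoxy)-2,3-dimethylbenzoate | COCOc1ccc(C)c(C)c1C(=O)OC | intermediate
5 | 3-bromo-1-(trimethylsilyl)prop-1-yne | C[Si](C)(C)C#CCBr | starting material
6 | methyl 2-(lithiomethyl)-6-(methoxymethoxy)-3-methylbenzoate | [Li]Cc1c(C)ccc(OCOC)c1C(=O)OC | intermediate (not isolated)
7 | methyl 6-(methoxymethoxy)-3-methyl-2-[4-(trimethylsilyl)but-3-yn-1-yl]benzoate | COCOc1ccc(C)c(CCC#C[Si](C)(C)C)c1C(=O)OC | intermediate
8 | (tert-butyldimethylsilyloxy)acetaldehyde | O=CCO[Si](C)(C)C(C)(C)C | starting material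
9 | methyl 2-[(3E)-5-{[tert-butyl(dimethyl)silyl]oxy}-4-hydroxy-3-[(trimethylsilyl)methylidene]pentyl]-6-(methoxymethoxy)-3-methylbenzoate, racemic | COCOc1ccc(C)c(CC/C(=C\[Si](C)(C)C)C(O)CO[Si](C)(C)C(C)(C)C)c1C(=O)OC | intermediate
10 | methyl 2-[(3E)-5-{[tert-butyl(dimethyl)silyl]oxy}-4-oxo-3-[(trimethylsilyl)methylidene]pentyl]-6-(methoxymethoxy)-3-methylbenzoate | COCOc1ccc(C)c(CC/C(=C\[Si](C)(C)C)C(=O)CO[Si](C)(C)C(C)(C)C)c1C(=O)OC | intermediate
11 | methyl 2-[(3E,4S)-5-{[tert-butyl(dimethyl)silyl]oxy}-4-hydroxy-3-[(trimethylsilyl)methylidene]pentyl]-6-(methoxymethoxy)-3-methylbenzoate | COCOc1ccc(C)c(CC/C(=C\[Si](C)(C)C)[C@H](O)CO[Si](C)(C)C(C)(C)C)c1C(=O)OC | intermediate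
12 | methyl 2-[(3E,4S)-5-{[tert-butyl(dimethyl)silyl]oxy}-4-[(methoxycarbonyl)oxy]-3-[(trimethylsilyl)methylidene]pentyl]-6-(methoxymethoxy)-3-methylbenzoate | COCOc1ccc(C)c(CC/C(=C\[Si](C)(C)C)[C@H](OC(=O)OC)CO[Si](C)(C)C(C)(C)C)c1C(=O)OC | intermediate
13 | methyl 2-[(3E,4S)-5-{[tert-butyl(dimethyl)silyl]oxy}-4-[(methoxycarbonyl)oxy]-3-[(trimethylsilyl)methylidene]pentyl]-6-hydroxy-3-methylbenzoate | COC(=O)c1c(O)ccc(C)c1CC/C(=C\[Si](C)(C)C)[C@H](OC(=O)OC)CO[Si](C)(C)C(C)(C)C | intermediate (key-step precursor)
14 | methyl (4aS,5S,6E)-5-({[tert-butyl(dimethyl)silyl]oxy}methyl)-4a-methyl-2-oxo-6-[(trimethylsilyl)methylidene]-2,4a,5,6,7,8-hexahydronaphthalene-1-carboxylate | C[Si](C)(C)/C=C1\CCC2=C(C(=O)OC)C(=O)C=C[C@@]2(C)[C@@H]1CO[Si](C)(C)C(C)(C)C | intermediate (key-step product)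
15 | methyl (4aS,5S,6E)-5-({[tert-butyl(dimethyl)silyl]oxy}methyl)-4a-methyl-2-oxo-6-[(trimethylsilyl)methylidene]-2,3,4,4a,5,6,7,8-octahydronaphthalene-1-carboxylate | C[Si](C)(C)/C=C1\CCC2=C(C(=O)OC)C(=O)CC[C@@]2(C)[C@@H]1CO[Si](C)(C)C(C)(C)C | intermediate
16 | methyl (4aS,5S,6E)-5-({[tert-butyl(dimethyl)silyl]oxy}methyl)-6-(iodomethylidene)-4a-methyl-2-oxo-2,3,4,4a,5,6,7,8-octahydronaphthalene-1-carboxylate | I/C=C1\CCC2=C(C(=O)OC)C(=O)CC[C@@]2(C)[C@@H]1CO[Si](C)(C)C(C)(C)C | intermediate
17 | lithium enolate of the trans-fused β-keto ester (O3–Li, C3=C4; H5 trans to the C10 methyl; C8=CH2; C4 not yet methylated) | C=C1CC[C@@H]2C(C(=O)OC)=C(O[Li])CC[C@@]2(C)[C@@H]1CO[Si](C)(C)C(C)(C)C | intermediate (not isolated)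
18 | methyl (1S,4aR,5R,8aS)-5-({[tert-butyl(dimethyl)silyl]oxy}methyl)-1,4a-dimethyl-6-methylidene-2-oxodecahydronaphthalene-1-carboxylate | C=C1CC[C@@H]2[C@](C)(C(=O)OC)C(=O)CC[C@@]2(C)[C@@H]1CO[Si](C)(C)C(C)(C)C | intermediate
19 | (1R,2R,4aR,5R,8aS)-5-({[tert-butyl(dimethyl)silyl]oxy}methyl)-1-(hydroxymethyl)-1,4a-dimethyl-6-methylidenedecahydronaphthalen-2-ol | C=C1CC[C@@H]2[C@](C)(CO)[C@H](O)CC[C@@]2(C)[C@@H]1CO[Si](C)(C)C(C)(C)C | intermediate
20 | acetonide of 19 (2,2-dimethyl-1,3-dioxane across O3 and the C4 CH2O; C11 tert-butyldimethylsilyl ether) | C=C1CC[C@@H]2[C@]3(C)COC(C)(C)O[C@@H]3CC[C@@]2(C)[C@@H]1CO[Si](C)(C)C(C)(C)C | intermediate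
21 | acetonide alcohol (20 with free C11 hydroxyl) | C=C1CC[C@@H]2[C@]3(C)COC(C)(C)O[C@@H]3CC[C@@]2(C)[C@@H]1CO | intermediate
22 | umbelliferone (7-hydroxy-2H-chromen-2-one) | Oc1ccc2ccc(=O)oc2c1 | starting material
23 | acetonide of 24 (C11–O7 coumarin ether of 21) | C=C1CC[C@@H]2[C@]3(C)COC(C)(C)O[C@@H]3CC[C@@]2(C)[C@@H]1COc1ccc2ccc(=O)oc2c1 | intermediate
24 | 7-{[(1R,4aS,5R,6R,8aR)-6-hydroxy-5-(hydroxymethyl)-5,8a-dimethyl-2-methylidenedecahydronaphthalen-1-yl]methoxy}-2H-chromen-2-one | C=C1CC[C@@H]2[C@](C)(CO)[C@H](O)CC[C@@]2(C)[C@@H]1COc1ccc2ccc(=O)oc2c1 | target

## Step count and least certain steps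

Total step count: 18. Longest linear sequence: 18 steps (1 to 24); 5, 8 and 22 are bought.

**Step 10 (key step).**
- Ionisation of a hindered, silyl-bearing trisubstituted alkene may be slow with the bulky diphosphine, and the allyl complex may then lose a β-hydrogen to a diene before C10 attacks.
- The closure may go through the arrangement that places the CH2OTBS arm over ring A, which means poor facial pairing at C10.
- The ester-bearing ortho carbon may compete.
- A smaller achiral phosphine is the first adjustment, since the configuration comes from the carbonate.
- The fallback uses known chemistry, the base-mediated intramolecular C-alkylation of a phenolate. It sets out from 11. The methoxymethyl ether is cleaved as in step 9 to the phenolic (S)-allylic alcohol F1. An Appel chlorination (PPh3, CCl4) gives, with inversion, the phenolic (R)-allylic chloride F2. KOtBu in t-BuOH/THF then lets C10 displace chloride with a second inversion. The silyl group still blocks the SN2′ site. The sequence returns to the route at 14.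

**Step 13.**
- Three events share one flask. Base formed on protonating the vinyl anion may cause a second methylation at C2, the C–I bond may be cleaved incompletely, and the protonation at C5 may lose its trans preference.
- The fallback separates the tasks and sets out from 15. Reductive methylation (Li, NH3, t-BuOH, then MeI) with the silyl group still in place gives the C12-silyl keto ester F3. NIS gives the C12-iodo keto ester F4. A radical reduction with Bu3SnH and AIBN removes iodine and returns to the route at 18.

**Step 7.**
- The two ketone substituents may be too similar in size for the catalyst, giving low enantiomeric purity. This would pass into 14, because the key step transfers the carbonate configuration and does not correct it.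

**Step 17.**
- Displacement at the β-branched C11 next to quaternary C10 may be slow, so the phosphonium intermediate may eliminate or be intercepted by the reduced azo reagent.
- The fallback sets out from 21. MsCl and Et3N give the C11 mesylate F5, which is displaced by the cesium phenoxide of 22 (Cs2CO3, DMF, 60 °C). It returns to the route at 23.

## Further compounds

F1 | step 10 | methyl 2-[(3E,4S)-5-{[tert-butyl(dimethyl)silyl]oxy}-4-hydroxy-3-[(trimethylsilyl)methylidene]pentyl]-6-hydroxy-3-methylbenzoate | COC(=O)c1c(O)ccc(C)c1CC/C(=C\[Si](C)(C)C)[C@H](O)CO[Si](C)(C)C(C)(C)C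
F2 | step 10 | methyl 2-[(3E,4R)-5-{[tert-butyl(dimethyl)silyl]oxy}-4-chloro-3-[(trimethylsilyl)methylidene]pentyl]-6-hydroxy-3-methylbenzoate | COC(=O)c1c(O)ccc(C)c1CC/C(=C\[Si](C)(C)C)[C@@H](Cl)CO[Si](C)(C)C(C)(C)C
F3 | step 13 | keto ester 18 carrying trimethylsilyl on C12 (E) | C[Si](C)(C)/C=C1\CC[C@@H]2[C@](C)(C(=O)OC)C(=O)CC[C@@]2(C)[C@@H]1CO[Si](C)(C)C(C)(C)C
F4 | step 13 | keto ester 18 carrying iodine on C12 (E) | I/C=C1\CC[C@@H]2[C@](C)(C(=O)OC)C(=O)CC[C@@]2(C)[C@@H]1CO[Si](C)(C)C(C)(C)C
F5 | step 17 | C11 methanesulfonate of acetonide alcohol 21 | C=C1CC[C@@H]2[C@]3(C)COC(C)(C)O[C@@H]3CC[C@@]2(C)[C@@H]1COS(C)(=O)=O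
A1 | alternative 1 | (bromomethyl)dimethylsilyl ether of the 4,10-dimethyl-Δ4-octalin-3-ol with a C9 dioxolane | BrC[Si](C)(C)O[C@@H]1CC[C@]2(C)C(CCCC23OCCO3)=C1C
A2 | alternative 1 | cis-fused oxasilolane on the trans-decalin with a C9 dioxolane | C[Si]1(C)O[C@@H]2CC[C@]3(C)[C@H](CCCC34OCCO4)[C@]2(C)C1
A3 | alternative 2 | acyclic triene: methyl (E)-3-methyl enoate linked through the C3/C4 acetonide to an (E,E)-1-(tert-butyldimethylsilyloxy) diene | COC(=O)/C=C(\C)CC[C@H]1OC(C)(C)OC[C@@]1(C)/C=C/C=C/O[Si](C)(C)C(C)(C)C
A4 | alternative 2 | trans-fused octalin with C8 silyl ether, C9 methyl ester and C3/C4 acetonide | CC(C)(C)[Si](C)(C)O[C@@H]1C=C[C@@H]2[C@]3(C)COC(C)(C)O[C@@H]3CC[C@@]2(C)[C@@H]1C(=O)OC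
A5 | alternative 3 | ring A acetonide carrying but-3-ynyl on C5 and methyl plus vinyl on C10 | C#CCC[C@@H]1[C@]2(C)COC(C)(C)O[C@@H]2CC[C@@]1(C)C=C
A6 | alternative 3 | decalin acetonide with exocyclic methylene and C11 pinacol boronate | C=C1CC[C@@H]2[C@]3(C)COC(C)(C)O[C@@H]3CC[C@@]2(C)[C@@H]1CB4OC(C)(C)C(C)(C)O4
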